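**Retrosynthetic overview**

- The enabling feature is the bond C7–C7a (indane numbering). C7 is a vinylic carbon of the cyclohexene ring, and C7a is β to the C2 ketone of the cyclopentanone ring with C1 in between, so C7a can be the β-carbon of a 2-methylenoate and C1–C2 a Dieckmann bond.
- Key disconnection: an alkenyllithium closes the six-membered ring first by 6-exo conjugate addition (C7–C7a); the ester enolate formed then closes the five-membered ring by Dieckmann acylation (C1–C2), in one flask from an acyclic iodo-triene acid.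
- The vicinal quaternary carbons C4–C5 come from an Ireland–Claisen rearrangement of an ester of a 2-ethyl-hexenedioic acid half-ester with a (1S)-1-phenyl-dienyl alcohol; this also delivers the (E)-styryl group and the free acid.
- The acid part comes from (5S)-menthyloxybutenolide by tandem Michael addition/ethylation (sets C3a), hydrolysis and Wittig olefination; the alcohol part comes from methyl (R)-mandelate.
- The end is a demethoxycarbonylation that lets C1 and C3 settle in the thermodynamic arrangement.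

Key step: step 13

Assumption: the chiral lithium amide in step 12 is used as the enantiomer matched to the (2S)-ester 18 for the ketene acetal with ethyl cis to the silyloxy group, given the known dependence of this enolisation on the α-stereocentre.

**Step 1**
Reactants: 1 5-hydroxyfuran-2(5H)-one; 2 (1S,2R,5S)-5-methyl-2-(propan-2-yl)cyclohexan-1-ol ((+)-menthol)
Product: 3 (5S)-5-{[(1S,2R,5S)-5-methyl-2-(propan-2-yl)cyclohexyl]oxy}furan-2(5H)-one
Conditions: camphorsulfonic acid (cat.), toluene, reflux (Dean–Stark); crystallisation from petroleum ether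
Reagents that add atoms: none
Why: acid-catalysed acetalisation of the lactol; the acetal centre epimerises under acid and the (5S)-diastereomer (mirror image of the well-known l-menthyl compound) should crystallise, so the stereocentre is set by crystallisation-driven equilibration.

**Step 2**
Reactants: 4 methyl propanoate; 3 (5S)-5-menthyloxyfuran-2(5H)-one
Product: 7 methyl 2-[(2S,3S,4S)-4-ethyl-2-{[(1S,2R,5S)-5-methyl-2-(propan-2-yl)cyclohexyl]oxy}-5-oxooxolan-3-yl]propanoate, via lithium enolate 5 (not isolated), via lactone enolate 6 (not isolated)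
Conditions: LiN(iPr)2, THF, −78 °C; 3, −78 °C; EtI, DMPU, −78 → −30 °C
Reagents that add atoms: iodoethane CCI
Why: tandem Michael addition–enolate alkylation on a 5-alkoxybutenolide: the ester enolate should add anti to the menthyloxy group and the lactone enolate should be ethylated anti to the new substituent (trans,trans lactone); the propanoate α-centre forms without control and is erased later.

**Step 3**
Reactants: 7 trans,trans-lactone acetal
Product: 8 methyl 2-[(3S,4S)-4-ethyl-2-hydroxy-5-oxooxolan-3-yl]propanoate (lactol)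
Conditions: CF3CO2H–H2O (4:1), 45 °C
Reagents that add atoms: water O
Why: acid hydrolysis of the acyloxy/alkoxy acetal releases menthol and gives the γ-lactol, the ring tautomer of the aldehyde acid, which keeps the stereocentre next to the masked aldehyde out of the enolisable open form.

**Step 4**
Reactants: 8 lactol
Product: 9 (2S,3S,4E)-2-ethyl-6-methoxy-3-(1-methoxy-1-oxopropan-2-yl)-5-methyl-6-oxohex-4-enoic acid
Conditions: Ph3P=C(CH3)CO2CH3 (1.5 equiv), toluene, 70 °C
Reagents that add atoms: methyl 2-(triphenyl-λ5-phosphanylidene)propanoate COC(=O)C(C)=P(c1ccccc1)(c1ccccc1)c1ccccc1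
Why: Wittig olefination of the open aldehyde-acid tautomer with a stabilised α-methyl ylide, which should be (E)-selective and is not stopped by the carboxylic acid formed.

**Step 5**
Reactants: 10 methyl (2R)-2-hydroxy-2-phenylacetate (methyl (R)-mandelate)
Product: 11 methyl (2R)-2-{[tert-butyl(dimethyl)silyl]oxy}-2-phenylacetate
Conditions: tBuMe2SiCl, imidazole, DMF, rt
Reagents that add atoms: tert-butyl(chloro)dimethylsilane CC(C)(C)[Si](C)(C)Cl
Why: standard silylation of the secondary alcohol; the chiral-pool stereocentre is untouched.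

**Step 6**
Reactants: 11 silyl ether
Product: 13 ethyl (2E,4S)-4-{[tert-butyl(dimethyl)silyl]oxy}-2-ethyl-4-phenylbut-2-enoate, via α-silyloxy aldehyde 12 (not isolated)
Conditions: iBu2AlH (1.05 equiv), CH2Cl2, −78 °C; then Ph3P=C(C2H5)CO2C2H5, −78 °C → rt
Reagents that add atoms: ethyl 2-(triphenyl-λ5-phosphanylidene)butanoate CCOC(=O)C(CC)=P(c1ccccc1)(c1ccccc1)c1ccccc1
Why: half-reduction to the configurationally labile aldehyde and immediate Wittig olefination with a stabilised α-ethyl ylide should avoid racemisation and give the (E)-enoate, which places the carbinol carbon cis to ethyl.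

**Step 7**
Reactants: 13 enoate
Product: 14 (2E,4S)-4-{[tert-butyl(dimethyl)silyl]oxy}-2-ethyl-4-phenylbut-2-en-1-ol
Conditions: iBu2AlH (2.2 equiv), CH2Cl2, −78 °C; aq. KNaC4H4O6 work-up
Reagents that add atoms: none
Why: 1,2-reduction of the conjugated ester to the allylic alcohol without touching the double bond geometry.

**Step 8**
Reactants: 14 allylic alcohol
Product: 15 (2E,4S)-4-{[tert-butyl(dimethyl)silyl]oxy}-2-ethyl-4-phenylbut-2-enal
Conditions: MnO2 (activated), CH2Cl2, rt
Reagents that add atoms: none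
Why: chemoselective allylic oxidation to the enal under neutral conditions.

**Step 9**
Reactants: 15 enal
Product: 16 tert-butyl{[(1S,2E,4Z)-3-ethyl-5-iodo-1-phenylhexa-2,4-dien-1-yl]oxy}dimethylsilane
Conditions: EtPPh3Br, n-BuLi, THF, rt; I2, −78 °C; NaN(SiMe3)2, −20 °C; then 15, −78 → −20 °C
Reagents that add atoms: ethyltriphenylphosphonium bromide CC[P+](c1ccccc1)(c1ccccc1)c1ccccc1.[Br-], iodine II
Why: Stork–Zhao olefination with the α-iodo ylide Ph3P=C(I)CH3, which is made in the flask from the phosphonium salt by deprotonation followed by iodination followed by a second deprotonation, should give the (Z)-2-iodoalkene (iodine cis to the chain), the geometry the later ring closure needs.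

**Step 10**
Reactants: 16 silyl ether
Product: 17 (1S,2E,4Z)-3-ethyl-5-iodo-1-phenylhexa-2,4-dien-1-ol
Conditions: Bu4NF, THF, 0 °C
Reagents that add atoms: none
Why: fluoride desilylation frees the secondary alcohol without affecting the iodo-diene.

**Step 11**
Reactants: 9 acid; 17 alcohol
Product: 18 1-[(1S,2E,4Z)-3-ethyl-5-iodo-1-phenylhexa-2,4-dien-1-yl] 6-methyl (2S,3S,4E)-2-ethyl-3-(1-methoxy-1-oxopropan-2-yl)-5-methylhex-4-enedioate
Conditions: DCC, DMAP (cat.), CH2Cl2, 0 °C → rt
Reagents that add atoms: none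
Why: Steglich esterification joins the two fragments under mild conditions that should spare the ionisable benzylic/allylic alcohol and the α-stereocentre.

**Step 12**
Reactants: 18 allylic ester
Product: 21 (2S,3S,4E)-2-ethyl-2-[(1E,3R,4Z)-3-ethyl-5-iodo-1-phenylhexa-1,4-dien-3-yl]-6-methoxy-3-(1-methoxy-1-oxopropan-2-yl)-5-methyl-6-oxohex-4-enoic acid, via bis(silyl ketene acetal) 19 (not isolated), via rearranged silyl ester 20 (not isolated)
Conditions: PhCH(CH2NC5H10)NHCH2CF3 (2.6 equiv, enantiomer chosen for the ketene acetal geometry of 19), n-BuLi (2.5 equiv), THF, −78 °C; 18; Me3SiCl/Et3N, −78 → 50 °C; 1 M HCl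
Reagents that add atoms: none
Why: Ireland–Claisen rearrangement through a chair with phenyl equatorial should transfer the carbinol chirality to the new quaternary carbon (3R) and give the (E)-styryl group, while the second quaternary centre follows from the ketene acetal geometry (ethyl cis to OSiMe3) enforced by the chiral amide matched to the α-stereocentre; the propanoate ester is silylated too and returns on work-up, and the γ-hydrogen of the enoate is held in the alkene plane by allylic strain and should not be removed.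

**Step 13**
Reactants: 21 iodo-triene acid
Product: 25 (3aS,4S,5R,7aR)-4,5-diethyl-1-(methoxycarbonyl)-1,3,7-trimethyl-2-oxo-5-[(E)-2-phenylethenyl]-2,3,3a,4,5,7a-hexahydro-1H-indene-4-carboxylic acid (C1 and C3 not defined), via sodium carboxylate 22 (not isolated), via alkenyllithium 23 (not isolated), via ester enolate 24 (not isolated)
Conditions: NaH (1.05 equiv), THF, 0 °C; t-BuLi (2.1 equiv), THF–Et2O–pentane, −100 → −40 °C; aq. NH4Cl then 1 M HCl
Reagents that add atoms: none
Why: After the acid is stored as its carboxylate, iodine–lithium exchange gives the (Z)-alkenyllithium with retention, which adds 6-exo-trig to the β-carbon of the (E)-2-methylenoate (future C7a) and closes the cyclohexene ring; the ester enolate so formed attacks the neighbouring propanoate ester in a 5-exo-trig Dieckmann acylation that closes the cyclopentanone and expels methoxide. The closest known reaction types are the halogen–metal-exchange-initiated intramolecular conjugate addition of alkenyllithiums to enoates and Michael-initiated ring closures that end in a Claisen condensation. The new stereocentre C7a is controlled by 1,3-allylic strain: the α-methyl group of the enoate forces the C–H bond of the neighbouring stereocentre (future C3a) into the plane of the acceptor, so the nucleophile tethered through the quaternary carbon attacks the face that leaves the two side arms trans, as the trans ring fusion requires. C1 (methyl/ester) and C3 form without control and are erased or equilibrated in step 14, and a Dieckmann closure in the other sense would converge on the same final ketone. The step needs the exchange to outrun attack of t-BuLi on the methyl esters and the ring closure to outrun proton transfer from the enolisable ester; the very low temperature, the carboxylate form of the acid and the gem-dialkyl effect of the two adjacent quaternary carbons in the tether should secure this.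

**Step 14**
Reactants: 25 β-keto ester acid
Product: 26 (1R,3R,3aS,4S,5R,7aS)-4,5-diethyl-1,3,7-trimethyl-2-oxo-5-[(E)-2-phenylethenyl]-2,3,3a,4,5,7a-hexahydro-1H-indene-4-carboxylic acid (dinorspiculoic acid A)
Conditions: LiCl (5 equiv), H2O (3 equiv), DMSO, 150 °C; aq. HCl work-up
Reagents that add atoms: none
Why: Krapcho demethoxycarbonylation of the α,α-disubstituted β-keto ester; under the hot, weakly basic conditions both α-centres of the cyclopentanone should settle with each methyl trans to its neighbouring ring-fusion substituent, which is the configuration of the target.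

**Compound list**

1 | 5-hydroxyfuran-2(5H)-one | O=C1C=CC(O)O1 | starting material
2 | (1S,2R,5S)-5-methyl-2-(propan-2-yl)cyclohexan-1-ol | O[C@H]1C[C@@H](C)CC[C@@H]1C(C)C | starting material
3 | (5S)-5-{[(1S,2R,5S)-5-methyl-2-(propan-2-yl)cyclohexyl]oxy}furan-2(5H)-one | O=C1C=C[C@@H](O[C@H]2C[C@@H](C)CC[C@@H]2C(C)C)O1 | intermediate
4 | methyl propanoate | CCC(=O)OC | starting material
5 | lithium 1-methoxyprop-1-en-1-olate | CC=C(OC)O[Li] | intermediate (not isolated)
6 | lithium (4R,5S)-4-(1-methoxy-1-oxopropan-2-yl)-5-{[(1S,2R,5S)-5-methyl-2-(propan-2-yl)cyclohexyl]oxy}-4,5-dihydrofuran-2-olate | [Li]OC1=C[C@H](C(C)C(=O)OC)[C@@H](O[C@H]2C[C@@H](C)CC[C@@H]2C(C)C)O1 | intermediate (not isolated)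
7 | methyl 2-[(2S,3S,4S)-4-ethyl-2-{[(1S,2R,5S)-5-methyl-2-(propan-2-yl)cyclohexyl]oxy}-5-oxooxolan-3-yl]propanoate | O=C1[C@@H](CC)[C@H](C(C)C(=O)OC)[C@@H](O[C@H]2C[C@@H](C)CC[C@@H]2C(C)C)O1 | intermediate
8 | methyl 2-[(3S,4S)-4-ethyl-2-hydroxy-5-oxooxolan-3-yl]propanoate | O=C1[C@@H](CC)[C@H](C(C)C(=O)OC)C(O)O1 | intermediate
9 | (2S,3S,4E)-2-ethyl-6-methoxy-3-(1-methoxy-1-oxopropan-2-yl)-5-methyl-6-oxohex-4-enoic acid | OC(=O)[C@@H](CC)[C@H](C(C)C(=O)OC)/C=C(\C)C(=O)OC | intermediate
10 | methyl (2R)-2-hydroxy-2-phenylacetate | COC(=O)[C@H](O)c1ccccc1 | starting material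
11 | methyl (2R)-2-{[tert-butyl(dimethyl)silyl]oxy}-2-phenylacetate | COC(=O)[C@H](O[Si](C)(C)C(C)(C)C)c1ccccc1 | intermediate
12 | (2R)-2-{[tert-butyl(dimethyl)silyl]oxy}-2-phenylacetaldehyde | O=C[C@H](O[Si](C)(C)C(C)(C)C)c1ccccc1 | intermediate (not isolated)
13 | ethyl (2E,4S)-4-{[tert-butyl(dimethyl)silyl]oxy}-2-ethyl-4-phenylbut-2-enoate | CC(C)(C)[Si](C)(C)O[C@H](c1ccccc1)/C=C(\CC)C(=O)OCC | intermediate
14 | (2E,4S)-4-{[tert-butyl(dimethyl)silyl]oxy}-2-ethyl-4-phenylbut-2-en-1-ol | CC(C)(C)[Si](C)(C)O[C@H](c1ccccc1)/C=C(\CC)CO | intermediate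
15 | (2E,4S)-4-{[tert-butyl(dimethyl)silyl]oxy}-2-ethyl-4-phenylbut-2-enal | CC(C)(C)[Si](C)(C)O[C@H](c1ccccc1)/C=C(\CC)C=O | intermediate
16 | tert-butyl{[(1S,2E,4Z)-3-ethyl-5-iodo-1-phenylhexa-2,4-dien-1-yl]oxy}dimethylsilane | CC(C)(C)[Si](C)(C)O[C@H](c1ccccc1)/C=C(\CC)/C=C(/C)I | intermediate
17 | (1S,2E,4Z)-3-ethyl-5-iodo-1-phenylhexa-2,4-dien-1-ol | O[C@H](c1ccccc1)/C=C(\CC)/C=C(/C)I | intermediate
18 | 1-[(1S,2E,4Z)-3-ethyl-5-iodo-1-phenylhexa-2,4-dien-1-yl] 6-methyl (2S,3S,4E)-2-ethyl-3-(1-methoxy-1-oxopropan-2-yl)-5-methylhex-4-enedioate | CC[C@H](C(=O)O[C@H](c1ccccc1)/C=C(\CC)/C=C(/C)I)[C@H](C(C)C(=O)OC)/C=C(\C)C(=O)OC | intermediate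
19 | bis(trimethylsilyl ketene acetal) of 18 (ethyl cis to OSiMe3 at the allyl ester; second ketene acetal at the propanoate) | CC/C(=C(\O[Si](C)(C)C)O[C@H](c1ccccc1)/C=C(\CC)/C=C(/C)I)[C@H](C(C)=C(OC)O[Si](C)(C)C)/C=C(\C)C(=O)OC | intermediate (not isolated)
20 | trimethylsilyl ester of 21 with the propanoate still as its trimethylsilyl ketene acetal | CC[C@@](/C=C/c1ccccc1)(/C=C(/C)I)[C@@](CC)(C(=O)O[Si](C)(C)C)[C@H](C(C)=C(OC)O[Si](C)(C)C)/C=C(\C)C(=O)OC | intermediate (not isolated)
21 | (2S,3S,4E)-2-ethyl-2-[(1E,3R,4Z)-3-ethyl-5-iodo-1-phenylhexa-1,4-dien-3-yl]-6-methoxy-3-(1-methoxy-1-oxopropan-2-yl)-5-methyl-6-oxohex-4-enoic acid | CC[C@@](/C=C/c1ccccc1)(/C=C(/C)I)[C@@](CC)(C(=O)O)[C@H](C(C)C(=O)OC)/C=C(\C)C(=O)OC | intermediate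
22 | sodium salt of 21 | CC[C@@](/C=C/c1ccccc1)(/C=C(/C)I)[C@@](CC)(C(=O)O[Na])[C@H](C(C)C(=O)OC)/C=C(\C)C(=O)OC | intermediate (not isolated)
23 | (Z)-alkenyllithium from 22 (lithium in place of iodine) | CC[C@@](/C=C/c1ccccc1)(/C=C(/C)[Li])[C@@](CC)(C(=O)O[Na])[C@H](C(C)C(=O)OC)/C=C(\C)C(=O)OC | intermediate (not isolated)
24 | lithium ester enolate of the cyclised cyclohexene (sodium carboxylate) | CC[C@@]1(/C=C/c2ccccc2)C=C(C)[C@H](C(C)=C(OC)O[Li])[C@@H](C(C)C(=O)OC)[C@]1(CC)C(=O)O[Na] | intermediate (not isolated)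
25 | (3aS,4S,5R,7aR)-4,5-diethyl-1-(methoxycarbonyl)-1,3,7-trimethyl-2-oxo-5-[(E)-2-phenylethenyl]-2,3,3a,4,5,7a-hexahydro-1H-indene-4-carboxylic acid | CC[C@@]1(/C=C/c2ccccc2)C=C(C)[C@H]2[C@@H](C(C)C(=O)C2(C)C(=O)OC)[C@]1(CC)C(=O)O | intermediate
26 | (1R,3R,3aS,4S,5R,7aS)-4,5-diethyl-1,3,7-trimethyl-2-oxo-5-[(E)-2-phenylethenyl]-2,3,3a,4,5,7a-hexahydro-1H-indene-4-carboxylic acid | CC[C@@]1(/C=C/c2ccccc2)C=C(C)[C@H]2[C@@H]([C@@H](C)C(=O)[C@@H]2C)[C@]1(CC)C(=O)O | target

**Step count and risks**

Total step count: 14. Longest linear sequence: 10 steps (steps 5–14, from methyl (R)-mandelate).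

Steps most likely to fail:

1. Step 13. The alkenyllithium may be quenched by proton transfer from the enolisable propanoate C–H, or tert-butyllithium may attack an ester before the exchange, so that no ring forms. The fallback sets out from 21 and closes the ring with a radical instead of an anion. With (Me3Si)3SiH and AIBN in benzene at 80 °C, 6-exo-trig cyclisation of the alkenyl radical onto the enoate, under the same allylic-strain control, should give (1S,2R,5S,6S)-1,2-diethyl-5,6-bis(1-methoxy-1-oxopropan-2-yl)-4-methyl-2-[(E)-2-phenylethenyl]cyclohex-3-ene-1-carboxylic acid F1. A separate Dieckmann condensation with LiN(SiMe3)2 (3.3 equiv, THF, −78 → 0 °C) then comes back to the route at 25. If it closes in the other sense it gives the regioisomer (3aR,4S,5R,7aS)-4,5-diethyl-3-(methoxycarbonyl)-1,3,7-trimethyl-2-oxo-5-[(E)-2-phenylethenyl]-2,3,3a,4,5,7a-hexahydro-1H-indene-4-carboxylic acid F2, which step 14 converts into 26 just as it does 25.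

2. Step 12. Enolisation of the hindered, doubly branched ester may give the ketene acetal of the other geometry or a mixture, which would scramble the configuration of the acid-bearing quaternary carbon. The fallback sets out from acid 9 and exchanges the alcohol partner, so that the other geometry (ethyl cis to the allyloxy group, as enolisation in THF–HMPA should favour) leads to the same product through the mirror-image chair. From methyl (S)-mandelate, the sequence of steps 5–10 is repeated with a (Z)-selective Still–Gennari olefination (ethyl 2-[bis(2,2,2-trifluoroethoxy)phosphoryl]butanoate, KN(SiMe3)2, 18-crown-6) in place of the Wittig reaction. This passes through methyl (2S)-2-{[tert-butyl(dimethyl)silyl]oxy}-2-phenylacetate F3, (2S)-2-{[tert-butyl(dimethyl)silyl]oxy}-2-phenylacetaldehyde F4 (not isolated), ethyl (2Z,4R)-4-{[tert-butyl(dimethyl)silyl]oxy}-2-ethyl-4-phenylbut-2-enoate F5, (2Z,4R)-4-{[tert-butyl(dimethyl)silyl]oxy}-2-ethyl-4-phenylbut-2-en-1-ol F6, (2Z,4R)-4-{[tert-butyl(dimethyl)silyl]oxy}-2-ethyl-4-phenylbut-2-enal F7 and tert-butyl{[(1R,2Z,4Z)-3-ethyl-5-iodo-1-phenylhexa-2,4-dien-1-yl]oxy}dimethylsilane F8, to (1R,2Z,4Z)-3-ethyl-5-iodo-1-phenylhexa-2,4-dien-1-ol F9. Esterification of 9 with this alcohol under the conditions of step 11 should give 1-[(1R,2Z,4Z)-3-ethyl-5-iodo-1-phenylhexa-2,4-dien-1-yl] 6-methyl (2S,3S,4E)-2-ethyl-3-(1-methoxy-1-oxopropan-2-yl)-5-methylhex-4-enedioate F10, whose Ireland–Claisen rearrangement comes back to the route at 21.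

3. Step 2. The basic ester enolate may add 1,2, exchange protons with the adduct, or the lactone may be alkylated twice in the one-flask sequence. The fallback sets out from 3 and separates the two events under non-basic conditions. Mukaiyama–Michael addition of (E)-1-methoxy-1-(trimethylsilyloxy)prop-1-ene with catalytic Me3SiOSO2CF3 (CH2Cl2, −78 °C) should give methyl 2-[(2S,3R)-2-{[(1S,2R,5S)-5-methyl-2-(propan-2-yl)cyclohexyl]oxy}-5-[(trimethylsilyl)oxy]-2,3-dihydrofuran-3-yl]propanoate F11. Work-up hydrolyses it to methyl 2-[(2S,3R)-2-{[(1S,2R,5S)-5-methyl-2-(propan-2-yl)cyclohexyl]oxy}-5-oxooxolan-3-yl]propanoate F12. Selective deprotonation of the lactone CH2 (LiN(iPr)2, 1.0 equiv, THF, −78 °C) and ethylation (EtI, DMPU) then come back to the route at 7.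

**Further compounds**

F1 | step 13 | (1S,2R,5S,6S)-1,2-diethyl-5,6-bis(1-methoxy-1-oxopropan-2-yl)-4-methyl-2-[(E)-2-phenylethenyl]cyclohex-3-ene-1-carboxylic acid | CC[C@@]1(/C=C/c2ccccc2)C=C(C)[C@H](C(C)C(=O)OC)[C@@H](C(C)C(=O)OC)[C@]1(CC)C(=O)O
F2 | step 13 | (3aR,4S,5R,7aS)-4,5-diethyl-3-(methoxycarbonyl)-1,3,7-trimethyl-2-oxo-5-[(E)-2-phenylethenyl]-2,3,3a,4,5,7a-hexahydro-1H-indene-4-carboxylic acid | CC[C@@]1(/C=C/c2ccccc2)C=C(C)[C@H]2[C@@H](C(C)(C(=O)OC)C(=O)C2C)[C@]1(CC)C(=O)O
F3 | step 12 | methyl (2S)-2-{[tert-butyl(dimethyl)silyl]oxy}-2-phenylacetate | COC(=O)[C@@H](O[Si](C)(C)C(C)(C)C)c1ccccc1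
F4 | step 12 | (2S)-2-{[tert-butyl(dimethyl)silyl]oxy}-2-phenylacetaldehyde | O=C[C@@H](O[Si](C)(C)C(C)(C)C)c1ccccc1
F5 | step 12 | ethyl (2Z,4R)-4-{[tert-butyl(dimethyl)silyl]oxy}-2-ethyl-4-phenylbut-2-enoate | CC(C)(C)[Si](C)(C)O[C@@H](c1ccccc1)/C=C(/CC)C(=O)OCC
F6 | step 12 | (2Z,4R)-4-{[tert-butyl(dimethyl)silyl]oxy}-2-ethyl-4-phenylbut-2-en-1-ol | CC(C)(C)[Si](C)(C)O[C@@H](c1ccccc1)/C=C(/CC)CO
F7 | step 12 | (2Z,4R)-4-{[tert-butyl(dimethyl)silyl]oxy}-2-ethyl-4-phenylbut-2-enal | CC(C)(C)[Si](C)(C)O[C@@H](c1ccccc1)/C=C(/CC)C=O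
F8 | step 12 | tert-butyl{[(1R,2Z,4Z)-3-ethyl-5-iodo-1-phenylhexa-2,4-dien-1-yl]oxy}dimethylsilane | CC(C)(C)[Si](C)(C)O[C@@H](c1ccccc1)/C=C(/CC)\C=C(\C)I
F9 | step 12 | (1R,2Z,4Z)-3-ethyl-5-iodo-1-phenylhexa-2,4-dien-1-ol | O[C@@H](c1ccccc1)/C=C(/CC)\C=C(\C)I
F10 | step 12 | 1-[(1R,2Z,4Z)-3-ethyl-5-iodo-1-phenylhexa-2,4-dien-1-yl] 6-methyl (2S,3S,4E)-2-ethyl-3-(1-methoxy-1-oxopropan-2-yl)-5-methylhex-4-enedioate | CC[C@H](C(=O)O[C@@H](c1ccccc1)/C=C(/CC)\C=C(\C)I)[C@H](C(C)C(=O)OC)/C=C(\C)C(=O)OC
F11 | step 2 | methyl 2-[(2S,3R)-2-{[(1S,2R,5S)-5-methyl-2-(propan-2-yl)cyclohexyl]oxy}-5-[(trimethylsilyl)oxy]-2,3-dihydrofuran-3-yl]propanoate | C[Si](C)(C)OC1=C[C@H](C(C)C(=O)OC)[C@@H](O[C@H]2C[C@@H](C)CC[C@@H]2C(C)C)O1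
F12 | step 2 | methyl 2-[(2S,3R)-2-{[(1S,2R,5S)-5-methyl-2-(propan-2-yl)cyclohexyl]oxy}-5-oxooxolan-3-yl]propanoate | O=C1C[C@H](C(C)C(=O)OC)[C@@H](O[C@H]2C[C@@H](C)CC[C@@H]2C(C)C)O1
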